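**Retrosynthetic overview**
- The target lactone comes from one hydrogenolysis of a cis-fused 2-aryloxetane–γ-lactone: the benzylic C–O bond of the oxetane is the masked pair "tertiary OH at C3 / CH2Ar at C4", held on the same face by the ring fusion.
- The C3 benzyl group comes from C-benzylation of the ring-fusion enolate of that bicycle with a benzylic bromide; the bicycle locks the configuration.
- The bicycle comes from an enantioselective intramolecular carbonyl–olefin [2+2] of a cinnamyl glyoxylate, which forms the C3–C4 bond and sets both stereocentres.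
- The glyoxylate comes from glyoxylic acid and O-benzylconiferyl alcohol, itself made from O-benzylvanillin by olefination and reduction.
- Ring order: γ-lactone and oxetane form together in step 4; the oxetane is opened in the last step; both arenes are bought.

Assumption: the copper complex is made beforehand from CuCl2, the ligand and AgSbF6; C7 of the bicycle is drawn as the expected exo-aryl isomer and is erased in step 7.
Abbreviation: (S,S)-t-Bu-box = 2,2'-(propane-2,2-diyl)bis[(4S)-4-tert-butyl-4,5-dihydro-1,3-oxazole].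

**Route**

Step 1
Reactants: 1 4-(benzyloxy)-3-methoxybenzaldehyde; 2 triethyl phosphonoacetate
Product: 4 ethyl (2E)-3-[4-(benzyloxy)-3-methoxyphenyl]prop-2-enoate, via sodium phosphonoacetate carbanion 3 (not isolated)
Conditions: NaH, THF, 0 °C; then 1, 0 °C to rt
Reagents that add atoms: none
Why: Horner–Wadsworth–Emmons olefination of an aromatic aldehyde with a stabilised phosphonate gives the (E)-cinnamate; no stereocentre is formed.

Step 2
Reactants: 4 ethyl (2E)-3-[4-(benzyloxy)-3-methoxyphenyl]prop-2-enoate
Product: 5 (2E)-3-[4-(benzyloxy)-3-methoxyphenyl]prop-2-en-1-ol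
Conditions: i-Bu2AlH (2.2 equiv), CH2Cl2, −78 °C; aq. potassium sodium tartrate
Reagents that add atoms: none
Why: 1,2-reduction of the conjugated ester by the aluminium hydride at low temperature gives the allylic alcohol and leaves the alkene and the benzyl ether untouched.

Step 3
Reactants: 5 (2E)-3-[4-(benzyloxy)-3-methoxyphenyl]prop-2-en-1-ol; 6 glyoxylic acid monohydrate
Product: 8 (2E)-3-[4-(benzyloxy)-3-methoxyphenyl]prop-2-en-1-yl 2-oxoacetate, via glyoxylate hydrate ester 7 (not isolated)
Conditions: DCC, DMAP (cat.), CH2Cl2, 0 °C to rt; filter; PhMe azeotrope, 4 Å molecular sieves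
Reagents that add atoms: none
Why: Steglich (carbodiimide/DMAP) esterification of the carboxyl group of the hydrate is neutral and so tolerates the acid-labile electron-rich cinnamyl alcohol; azeotropic drying cracks the gem-diol to the free aldehyde.

Step 4
Reactants: 8 (2E)-3-[4-(benzyloxy)-3-methoxyphenyl]prop-2-en-1-yl 2-oxoacetate
Product: 9 (1R,5S,7S)-7-[4-(benzyloxy)-3-methoxyphenyl]-3,6-dioxabicyclo[3.2.0]heptan-4-one
Conditions: [Cu((S,S)-t-Bu-box)](SbF6)2 (10 mol%), 4 Å molecular sieves, CH2Cl2 (0.005 M), −40 to 0 °C; Et3N, filtration through basic Al2O3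
Reagents that add atoms: none
Why: Proposed new method: an enantioselective intramolecular carbonyl–olefin formal [2+2] cycloaddition, in which the divalent copper bis(oxazoline) dication chelates the glyoxylate as in the known copper–bis(oxazoline) glyoxylate–ene reaction and the tethered 4-alkoxystyrene attacks the Si face of the aldehyde through its non-benzylic carbon (5-exo, closing the lactone); bond formation at that carbon leaves no ene hydrogen and the substrate has no second arene, so the p-alkoxybenzyl cation/copper alkoxide pair collapses to the 2-aryloxetane, forming lactone and oxetane in one operation; the ligand sets C5 as S and the obligatory cis fusion of the [3.2.0] bicycle then fixes C1 as R; closest known reaction types are the copper–bis(oxazoline) glyoxylate–ene reaction, Lewis-acid formal [2+2] oxetane formation from activated carbonyl compounds and electron-rich alkenes, and the oxetane-forming half of Lewis-acid carbonyl–olefin metathesis.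

Step 5
Reactants: 10 [4-(benzyloxy)-3-methoxyphenyl]methanol
Product: 11 1-(benzyloxy)-4-(bromomethyl)-2-methoxybenzene
Conditions: PBr3 (0.4 equiv), Et2O, 0 °C
Reagents that add atoms: phosphorus tribromide, BrP(Br)Br
Why: SN2 bromination of the benzylic alcohol through its phosphite ester; the electron-rich bromide is used at once.

Step 6
Reactants: 9 (1R,5S,7S)-7-[4-(benzyloxy)-3-methoxyphenyl]-3,6-dioxabicyclo[3.2.0]heptan-4-one; 11 1-(benzyloxy)-4-(bromomethyl)-2-methoxybenzene
Product: 13 (1R,5S,7S)-5-[4-(benzyloxy)-3-methoxybenzyl]-7-[4-(benzyloxy)-3-methoxyphenyl]-3,6-dioxabicyclo[3.2.0]heptan-4-one, via lithium enolate of the bicyclic lactone 12 (not isolated)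
Conditions: LiN(i-Pr)2 (1.1 equiv), THF, −78 °C; then 11, −78 to −40 °C
Reagents that add atoms: none
Why: Lactone enolate alkylation: the α-CH carries the oxetane oxygen and has no β-leaving group, and the ring-fusion enolate can only be attacked on its convex face, so the benzyl group necessarily ends up trans to C7 with C5 still S.

Step 7
Reactants: 13 (1R,5S,7S)-5-[4-(benzyloxy)-3-methoxybenzyl]-7-[4-(benzyloxy)-3-methoxyphenyl]-3,6-dioxabicyclo[3.2.0]heptan-4-one
Product: 14 (3S,4S)-3-hydroxy-3,4-bis(4-hydroxy-3-methoxybenzyl)oxolan-2-one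
Conditions: H2 (1 atm), 10% Pd/C, EtOAc–EtOH, rt
Reagents that add atoms: none
Why: Catalytic hydrogenolysis cleaves the two benzyl ethers and the strained benzylic C7–O bond of the oxetane but not the C5–O bond, so the tertiary alcohol appears with retention and C7 becomes the methylene of the C4 benzyl group; the neutral medium avoids ionising the oxetane.

**Compound list**
1 | 4-(benzyloxy)-3-methoxybenzaldehyde | O=Cc1ccc(OCc2ccccc2)c(OC)c1 | starting material
2 | triethyl phosphonoacetate | CCOC(=O)CP(=O)(OCC)OCC | starting material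
3 | sodium salt of the triethyl phosphonoacetate carbanion | CCOC(=O)[CH-]P(=O)(OCC)OCC.[Na+] | intermediate
4 | ethyl (2E)-3-[4-(benzyloxy)-3-methoxyphenyl]prop-2-enoate | CCOC(=O)/C=C/c1ccc(OCc2ccccc2)c(OC)c1 | intermediate
5 | (2E)-3-[4-(benzyloxy)-3-methoxyphenyl]prop-2-en-1-ol | OC/C=C/c1ccc(OCc2ccccc2)c(OC)c1 | intermediate
6 | glyoxylic acid monohydrate (2,2-dihydroxyacetic acid) | OC(O)C(=O)O | starting material
7 | (2E)-3-[4-(benzyloxy)-3-methoxyphenyl]prop-2-en-1-yl 2,2-dihydroxyacetate | OC(O)C(=O)OC/C=C/c1ccc(OCc2ccccc2)c(OC)c1 | intermediate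
8 | (2E)-3-[4-(benzyloxy)-3-methoxyphenyl]prop-2-en-1-yl 2-oxoacetate | O=CC(=O)OC/C=C/c1ccc(OCc2ccccc2)c(OC)c1 | intermediate
9 | (1R,5S,7S)-7-[4-(benzyloxy)-3-methoxyphenyl]-3,6-dioxabicyclo[3.2.0]heptan-4-one | O=C1OC[C@@H]2[C@@H](c3ccc(OCc4ccccc4)c(OC)c3)O[C@H]12 | intermediate
10 | [4-(benzyloxy)-3-methoxyphenyl]methanol | OCc1ccc(OCc2ccccc2)c(OC)c1 | starting material
11 | 1-(benzyloxy)-4-(bromomethyl)-2-methoxybenzene | BrCc1ccc(OCc2ccccc2)c(OC)c1 | intermediate
12 | lithium enolate of 9 | [Li+].[O-]C1=C2O[C@H](c3ccc(OCc4ccccc4)c(OC)c3)[C@H]2CO1 | intermediate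
13 | (1R,5S,7S)-5-[4-(benzyloxy)-3-methoxybenzyl]-7-[4-(benzyloxy)-3-methoxyphenyl]-3,6-dioxabicyclo[3.2.0]heptan-4-one | O=C1OC[C@@H]2[C@@H](c3ccc(OCc4ccccc4)c(OC)c3)O[C@]12Cc1ccc(OCc2ccccc2)c(OC)c1 | intermediate
14 | (3S,4S)-3-hydroxy-3,4-bis(4-hydroxy-3-methoxybenzyl)oxolan-2-one | COc1cc(C[C@H]2COC(=O)[C@]2(O)Cc2ccc(O)c(OC)c2)ccc1O | target

**Step count**
Total: 7 steps. Longest linear sequence: 6 steps (1 → 4 → 5 → 8 → 9 → 13 → 14); step 5 (10 → 11) is a one-step side branch.

**Steps most likely to fail**

1. Step 4 (the [2+2]). It needs the minor s-cis rotamer of the ester. The copper-bound cinnamyl ester may ionise. Under the Lewis acid the oxetane can reopen to the benzylic cation and drift to the 4-arylidene lactone or to oligomers. Fallback, a three-component interception giving a strain-free ring: setting out from 8, the same copper complex is used in CH2Cl2–acetone, so that the benzylic cation is captured by acetone and the copper alkoxide closes the oxocarbenium ion (the chemistry that turns epoxides into acetonides under Lewis acids). This gives the cis-fused acetonide lactone F1. LiN(i-Pr)2 and 11 then give the C3-benzylated acetonide lactone F2. H2 over Pd(OH)2/C cleaves the benzylic C–O bond, lets the hemiketal shed acetone and removes both benzyl ethers, coming back to the route at 14.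

2. Step 6 (alkylation at the ring fusion). The strained, hindered enolate may alkylate slowly or on oxygen, and 13 is acid-sensitive, so it needs base-washed silica. Fallback, opening the oxetane first and relying on 1,2-induction: setting out from 9, Et3SiH/BF3·OEt2 (CH2Cl2, −78 °C) reduces the benzylic C–O bond to give (3S,4S)-4-[4-(benzyloxy)-3-methoxybenzyl]-3-hydroxyoxolan-2-one F3. Its dianion (LiN(i-Pr)2, 2.2 equiv, THF–DMPU, −78 °C) is benzylated by 11 anti to the C4 benzyl group to give (3S,4S)-3,4-bis[4-(benzyloxy)-3-methoxybenzyl]-3-hydroxyoxolan-2-one F4. H2 over 10% Pd/C returns to the route at 14.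

3. Step 3 (glyoxylate ester). Carbodiimide coupling of the hydrate can give acylal oligomers, and incomplete cracking of the hydrate would poison step 4. Fallback, acylating first and oxidising afterwards: setting out from 5, bromoacetyl bromide/pyridine gives the cinnamyl bromoacetate F5. AgNO3 in MeCN exchanges bromide for nitrate to give the cinnamyl nitrooxyacetate F6. NaOAc in DMSO (Kornblum nitrate-ester oxidation) eliminates nitrite and comes back to the route at 8.

**Further compounds**
F1 | step 4 | cis-fused acetonide (2,2-dimethyl-1,3-dioxane) of (3S,4R)-4-{(S)-[4-(benzyloxy)-3-methoxyphenyl](hydroxy)methyl}-3-hydroxyoxolan-2-one | O=C1OC[C@@H]2[C@@H](c3ccc(OCc4ccccc4)c(OC)c3)OC(C)(C)O[C@H]12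
F2 | step 4 | the same acetonide carrying a 4-(benzyloxy)-3-methoxybenzyl group at C3 of the lactone (3S,4R) | O=C1OC[C@@H]2[C@@H](c3ccc(OCc4ccccc4)c(OC)c3)OC(C)(C)O[C@]12Cc1ccc(OCc2ccccc2)c(OC)c1
F3 | step 6 | (3S,4S)-4-[4-(benzyloxy)-3-methoxybenzyl]-3-hydroxyoxolan-2-one | O[C@@H]1C(=O)OC[C@@H]1Cc1ccc(OCc2ccccc2)c(OC)c1
F4 | step 6 | (3S,4S)-3,4-bis[4-(benzyloxy)-3-methoxybenzyl]-3-hydroxyoxolan-2-one | COc1cc(C[C@H]2COC(=O)[C@]2(O)Cc2ccc(OCc3ccccc3)c(OC)c2)ccc1OCc1ccccc1
F5 | step 3 | (2E)-3-[4-(benzyloxy)-3-methoxyphenyl]prop-2-en-1-yl bromoacetate | BrCC(=O)OC/C=C/c1ccc(OCc2ccccc2)c(OC)c1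
F6 | step 3 | (2E)-3-[4-(benzyloxy)-3-methoxyphenyl]prop-2-en-1-yl (nitrooxy)acetate | [O-][N+](=O)OCC(=O)OC/C=C/c1ccc(OCc2ccccc2)c(OC)c1
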